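**Retrosynthetic overview**

1. The target is (3S,4R)-3-aroyl-4-(veratrylmethyl)-γ-butyrolactone; the last disconnection is the O-benzyl ether on the guaiacyl phenol (hydrogenolysis).
2. Key disconnection: the C2–C3 bond of the lactone ring (lactone C=O carbon to the α-carbon that carries the aroyl group), made by a 5-exo-trig Claisen-type attack of an aryl ketone enolate on an O-tethered imidazole-1-carboxylate. The tether is itself assembled in the same flask from three components: (R)-4-(veratrylmethyl)butyrolactone, 4-benzyloxy-3-methoxyphenyllithium, and CDI as the new carbonyl carbon.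
3. Enabling feature: C3 lies between the aryl ketone C=O and the lactone C2=O (a β-keto lactone). C3 is therefore the natural enolate carbon and the only α-carbon the aryl ketone has. The ring oxygen O1 sits 1,4 to the ketone carbon, which is the γ-hydroxy ketone an aryllithium releases from a γ-lactone. The doubly activated C3–H lets the 3,4-trans arrangement settle thermodynamically from C4.
4. C4 is set earlier by asymmetric hydrogenation of the Stobbe half-ester from veratraldehyde and dimethyl succinate; chemoselective ester reduction and lactonisation then give the (R)-lactone.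
5. Ring order: the building-block γ-lactone is closed first (step 3) and opened in the key step; the target's lactone ring, with the carbonyl transposed, is closed in the key step; both benzene rings are bought.

Key step: step 4

Assumption (chemistry): the target is treated as the keto tautomer whose 3,4-trans configuration is the thermodynamic one at the acidic C3–H. The (S,S) ligand antipode in step 2 is assigned by analogy with itaconate half-esters and would be exchanged for its mirror image if correlation of the lactone showed the opposite sense.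

**Step 1**
Reactants: 1 3,4-dimethoxybenzaldehyde; 2 dimethyl succinate
Product: 3 (E)-4-(3,4-dimethoxyphenyl)-3-(methoxycarbonyl)but-3-enoic acid
Conditions: NaOMe (2.2 equiv), MeOH, reflux; then aq. HCl
Reagents that add atoms: none
Why: Stobbe condensation, in which the succinate enolate adds to the aldehyde, the aldolate lactonises to a paraconate ester and irreversible E1cB ring-opening gives the carboxylate, which should deliver the E half-ester (aryl trans to the ester).

**Step 2**
Reactants: 3 (E)-4-(3,4-dimethoxyphenyl)-3-(methoxycarbonyl)but-3-enoic acid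
Product: 4 (R)-4-(3,4-dimethoxyphenyl)-3-(methoxycarbonyl)butanoic acid
Conditions: H2 (5 bar), [Rh(cod)((S,S)-Et-DuPHOS)]BF4 (0.5 mol %), NaOMe (10 mol %), MeOH, rt
Reagents that add atoms: none
Why: Rhodium-catalysed asymmetric hydrogenation of an itaconate-type half-ester, in which the carboxylate and the alkene chelate the cationic rhodium–bisphosphine centre so that hydrogen is delivered to one enantiotopic face and the ligand sets the stereocentre (R; it becomes C4 of the target).

**Step 3**
Reactants: 4 (R)-4-(3,4-dimethoxyphenyl)-3-(methoxycarbonyl)butanoic acid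
Product: 6 (R)-4-(3,4-dimethoxybenzyl)dihydrofuran-2(3H)-one, via hydroxy acid 5 (not isolated)
Conditions: KOH (1.0 equiv), EtOH, 0 °C; CaCl2/NaBH4 [Ca(BH4)2], EtOH, –10 °C → rt; then 3 M HCl, rt
Reagents that add atoms: none
Why: Chemoselective borohydride reduction, in which the acid terminus is protected as its potassium carboxylate so that Ca(BH4)2 reduces only the methyl ester, followed by acid-catalysed lactonisation of the hydroxy acid, with the stereocentre untouched because no free base remains after salt formation.

**Step 4**
Reactants: 6 (R)-4-(3,4-dimethoxybenzyl)dihydrofuran-2(3H)-one; 7 1-(benzyloxy)-4-bromo-2-methoxybenzene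
Product: 12 (3S,4R)-3-[4-(benzyloxy)-3-methoxybenzoyl]-4-(3,4-dimethoxybenzyl)dihydrofuran-2(3H)-one, via aryllithium 8 (not isolated), via lithium lactolate 9 (not isolated), via lithium keto-alkoxide 10 (not isolated), via imidazole-1-carboxylate 11 (not isolated)
Conditions: 7, n-BuLi (1.0 equiv), THF, –78 °C; add to 6 (1.05 equiv), THF, –78 → 0 °C; cannulate into CDI (1.2 equiv), THF, 0 °C → rt; LiN(SiMe3)2 (1.3 equiv), –78 → 0 °C; aq. HCl; then Et3N (5 mol %), CH2Cl2, rt
Reagents that add atoms: 1,1'-carbonyldiimidazole (CDI), O=C(n1ccnc1)n1ccnc1
Why: Aryllithium 8 adds once to the lactone carbonyl of 6 at –78 °C to give the tetrahedral lactolate 9, which opens on warming to the conjugated aryl ketone alkoxide 10; CDI O-acylates the alkoxide to the imidazole-1-carboxylate 11, and LiN(SiMe3)2 then forms the only possible ketone enolate, whose carbon attacks the tethered carbonyl and expels imidazolide, so the lactone C2–C3 bond is formed last and closes the ring. The closest known reaction types are the mono-addition of organolithiums to γ-lactones giving γ-hydroxy ketones, the alkoxycarbonylation of alkoxides by CDI, and the intramolecular Claisen (Dieckmann-type) C-acylation of a ketone enolate by a carbonate or acyl imidazole. The γ-butyrolactone closes in the 5-exo-trig mode (addition–elimination at the tethered C=O), which should be preferred over O-attack leading to a seven-membered enol carbonate. C4 is carried over unchanged from 6 because it is β to the ketone, never enolisable and flanked by no leaving group; C3 is set under thermodynamic control, since the product forms as its lithium β-keto lactone enolate and the doubly activated C3–H equilibrates (cat. Et3N) to the trans isomer with the aroyl and veratrylmethyl groups on opposite faces. The step needs mono-addition of 8 (secured by the stability of 9 at –78 °C and by 8 being the limiting reagent), O-acylation before C-acylation (secured by adding CDI to the lithium alkoxide before any strong base is present), and regioselective enolisation with C-cyclisation (secured by the single α-CH2 of the aryl ketone, the five-membered ring size and the lithium counter-ion).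

**Step 5**
Reactants: 12 (3S,4R)-3-[4-(benzyloxy)-3-methoxybenzoyl]-4-(3,4-dimethoxybenzyl)dihydrofuran-2(3H)-one
Product: 13 (3S,4R)-4-(3,4-dimethoxybenzyl)-3-(4-hydroxy-3-methoxybenzoyl)dihydrofuran-2(3H)-one
Conditions: H2 (1 atm), 10% Pd/C, EtOAc, rt
Reagents that add atoms: none
Why: Hydrogenolysis of the benzyl aryl ether on palladium, under which the electron-rich aryl ketone, the lactone and the methyl ethers should be inert at 1 atm, while C3 remains at its thermodynamic trans configuration.

**Compound list**

1 | 3,4-dimethoxybenzaldehyde (veratraldehyde) | COc1ccc(C=O)cc1OC | starting material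
2 | dimethyl succinate | COC(=O)CCC(=O)OC | starting material
3 | (E)-4-(3,4-dimethoxyphenyl)-3-(methoxycarbonyl)but-3-enoic acid | COC(=O)/C(CC(=O)O)=C/c1ccc(OC)c(OC)c1 | intermediate
4 | (R)-4-(3,4-dimethoxyphenyl)-3-(methoxycarbonyl)butanoic acid | COC(=O)[C@@H](CC(=O)O)Cc1ccc(OC)c(OC)c1 | intermediate
5 | (R)-4-(3,4-dimethoxyphenyl)-3-(hydroxymethyl)butanoic acid (not isolated) | OC[C@@H](CC(=O)O)Cc1ccc(OC)c(OC)c1 | intermediate
6 | (R)-4-(3,4-dimethoxybenzyl)dihydrofuran-2(3H)-one | O=C1C[C@@H](Cc2ccc(OC)c(OC)c2)CO1 | intermediate
7 | 1-(benzyloxy)-4-bromo-2-methoxybenzene | COc1cc(Br)ccc1OCc1ccccc1 | starting material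
8 | [4-(benzyloxy)-3-methoxyphenyl]lithium (not isolated) | [Li]c1ccc(OCc2ccccc2)c(OC)c1 | intermediate
9 | lithium (4R)-2-[4-(benzyloxy)-3-methoxyphenyl]-4-(3,4-dimethoxybenzyl)tetrahydrofuran-2-olate, both epimers at the hemiketal carbon (not isolated) | [Li+].[O-]C1(c2ccc(OCc3ccccc3)c(OC)c2)C[C@@H](Cc2ccc(OC)c(OC)c2)CO1 | intermediate
10 | lithium (R)-4-[4-(benzyloxy)-3-methoxyphenyl]-2-(3,4-dimethoxybenzyl)-4-oxobutan-1-olate (not isolated) | [Li+].[O-]C[C@H](Cc1ccc(OC)c(OC)c1)CC(=O)c1ccc(OCc2ccccc2)c(OC)c1 | intermediate
11 | (R)-4-[4-(benzyloxy)-3-methoxyphenyl]-2-(3,4-dimethoxybenzyl)-4-oxobutyl 1H-imidazole-1-carboxylate (not isolated) | O=C(OC[C@H](Cc1ccc(OC)c(OC)c1)CC(=O)c1ccc(OCc2ccccc2)c(OC)c1)n1ccnc1 | intermediate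
12 | (3S,4R)-3-[4-(benzyloxy)-3-methoxybenzoyl]-4-(3,4-dimethoxybenzyl)dihydrofuran-2(3H)-one | COc1cc(C(=O)[C@H]2C(=O)OC[C@@H]2Cc2ccc(OC)c(OC)c2)ccc1OCc1ccccc1 | intermediate
13 | (3S,4R)-4-(3,4-dimethoxybenzyl)-3-(4-hydroxy-3-methoxybenzoyl)dihydrofuran-2(3H)-one | COc1cc(C(=O)[C@H]2C(=O)OC[C@@H]2Cc2ccc(OC)c(OC)c2)ccc1O | target

**Step count**

Total steps: 5. Longest linear sequence: 5 steps (1 → 3 → 4 → 6 → 12 → 13); 7 enters in step 4.

**Steps most likely to fail, with fallbacks**

Step 4. What may go wrong: a second addition of 8 to the ketone as the lactolate opens; acylation of the closed hemiketal alkoxide by CDI followed by elimination to a dihydrofuran; or carbonate dimerisation of the alkoxide. The fallback sets out from 6 and keeps the same ring closure but builds the open-chain precursor stepwise. Aminolysis of 6 with MeNH(OMe)·HCl/AlMe3 (CH2Cl2, 0 °C → rt) should give the hydroxy Weinreb amide (R)-4-(3,4-dimethoxyphenyl)-3-(hydroxymethyl)-N-methoxy-N-methylbutanamide F1. Deprotonation of its hydroxyl with i-PrMgCl (1.0 equiv) and addition of 8 (1.3 equiv, THF, –78 → 0 °C) should then give, after aq. NH4Cl, the neutral keto alcohol (R)-1-[4-(benzyloxy)-3-methoxyphenyl]-3-(3,4-dimethoxybenzyl)-4-hydroxybutan-1-one F2; the N-methoxy-N-methyl chelate blocks over-addition. F2 is isolated and treated with CDI (CH2Cl2, rt), which should acylate only the primary hydroxyl. The route is rejoined at 11, now an isolated compound, which is closed with LiN(SiMe3)2 as in step 4 to give 12.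

Step 2. What may go wrong: insufficient or reversed enantiofacial selectivity in the hydrogenation of the β-aryl itaconate half-ester (E/Z content, ligand match). The fallback sets out from 3. Non-selective hydrogenation (H2, Pd/C, MeOH) should give racemic 4-(3,4-dimethoxyphenyl)-3-(methoxycarbonyl)butanoic acid F3. Classical resolution by crystallisation with 1-phenylethylamine should give the salt 1-phenylethylammonium (R)-4-(3,4-dimethoxyphenyl)-3-(methoxycarbonyl)butanoate F4; the amine antipode is chosen so that the salt of the R acid is the less soluble one. Liberation with aq. HCl returns to the route at 4.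

Step 3. What may go wrong: loss of chemoselectivity, with reduction reaching the carboxylate terminus or stopping short at the ester, or partial epimerisation α to the ester before reduction. The fallback sets out from 4. The acid is masked with tert-butyl 2,2,2-trichloroacetimidate (cat. BF3·OEt2, CH2Cl2/cyclohexane) to give the diester 4-tert-butyl 1-methyl (R)-2-(3,4-dimethoxybenzyl)butanedioate F5. LiBH4 (THF, 0 °C) should reduce the methyl ester and spare the hindered tert-butyl ester, giving tert-butyl (R)-4-(3,4-dimethoxyphenyl)-3-(hydroxymethyl)butanoate F6. CF3CO2H/CH2Cl2 then cleaves the tert-butyl ester with lactonisation, returning to the route at 6.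

**Further compounds**

F1 | step 4 | (R)-4-(3,4-dimethoxyphenyl)-3-(hydroxymethyl)-N-methoxy-N-methylbutanamide | CON(C)C(=O)C[C@H](CO)Cc1ccc(OC)c(OC)c1
F2 | step 4 | (R)-1-[4-(benzyloxy)-3-methoxyphenyl]-3-(3,4-dimethoxybenzyl)-4-hydroxybutan-1-one | OC[C@H](Cc1ccc(OC)c(OC)c1)CC(=O)c1ccc(OCc2ccccc2)c(OC)c1
F3 | step 2 | rac-4-(3,4-dimethoxyphenyl)-3-(methoxycarbonyl)butanoic acid | COC(=O)C(CC(=O)O)Cc1ccc(OC)c(OC)c1
F4 | step 2 | 1-phenylethylammonium (R)-4-(3,4-dimethoxyphenyl)-3-(methoxycarbonyl)butanoate (single amine antipode, whose configuration the SMILES omits) | COC(=O)[C@@H](CC(=O)[O-])Cc1ccc(OC)c(OC)c1.CC([NH3+])c1ccccc1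
F5 | step 3 | 4-tert-butyl 1-methyl (R)-2-(3,4-dimethoxybenzyl)butanedioate | COC(=O)[C@@H](CC(=O)OC(C)(C)C)Cc1ccc(OC)c(OC)c1
F6 | step 3 | tert-butyl (R)-4-(3,4-dimethoxyphenyl)-3-(hydroxymethyl)butanoate | OC[C@@H](CC(=O)OC(C)(C)C)Cc1ccc(OC)c(OC)c1
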